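## Retrosynthetic overview

1. Target 17 comes from acetylation of the threo alcohol 16; the C9 methyl comes from deoxygenation of a primary carbinol (tosylate, then hydride) while O-7 is masked as a TBS ether.
2. The C7–C8 bond and both stereocentres come from an Evans syn-aldol between the Z-boron enolate of aryloxyacetyl imide 7 and 3,4,5-trimethoxybenzaldehyde 8.
3. Imide 7 comes from aryloxyacetic acid 4 and (S)-4-benzyloxazolidin-2-one 5; acid 4 comes from methoxyeugenol 1 and ethyl bromoacetate 2 (aryl ether C–O bond made first).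
4. No ring is formed: both benzene rings are bought intact, and the oxazolidinone is a temporary auxiliary that is cleaved off again.

Assumption: 4-allyl-2,6-dimethoxyphenol (methoxyeugenol, a flavour chemical) is bought as such. The target is the (7R,8R)-threo acetate, i.e. (1R,2R) in propane numbering.

## Route

Step 1
Reactants: 1 4-allyl-2,6-dimethoxyphenol; 2 ethyl bromoacetate
Product: 3 ethyl 2-(4-allyl-2,6-dimethoxyphenoxy)acetate
Conditions: K2CO3, acetone, reflux
Reagents that add atoms: none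
Why: Williamson ether synthesis in which the phenoxide of 1 displaces bromide from the activated α-bromo ester by SN2, the weak base leaving the allyl group unisomerised.

Step 2
Reactants: 3 ethyl 2-(4-allyl-2,6-dimethoxyphenoxy)acetate
Product: 4 2-(4-allyl-2,6-dimethoxyphenoxy)acetic acid
Conditions: LiOH·H2O, THF/H2O (3:1), rt; then 1 M HCl
Reagents that add atoms: lithium hydroxide, [Li+].[OH-] (its oxygen becomes the acid OH)
Why: Saponification (BAc2 ester hydrolysis) at room temperature cleaves only the ethyl ester, the aryl ethers and the allyl group being inert.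

Step 3
Reactants: 4 2-(4-allyl-2,6-dimethoxyphenoxy)acetic acid; 5 (S)-4-benzyloxazolidin-2-one
Product: 7 (S)-3-[2-(4-allyl-2,6-dimethoxyphenoxy)acetyl]-4-benzyloxazolidin-2-one, via pivalic mixed anhydride 6 (not isolated)
Conditions: PivCl, Et3N, THF, −20 °C; then 5, LiCl, −20 °C → rt
Reagents that add atoms: pivaloyl chloride, CC(C)(C)C(=O)Cl (its acyl group is carried only in 6 and leaves again on the way to 7)
Why: N-acylation of the Evans auxiliary through a mixed anhydride, in which the lithium-activated oxazolidinone attacks the unhindered aryloxyacetyl carbonyl of 6 and not the tert-butyl-shielded one, the auxiliary stereocentre being untouched.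

Step 4
Reactants: 7 (S)-3-[2-(4-allyl-2,6-dimethoxyphenoxy)acetyl]-4-benzyloxazolidin-2-one; 8 3,4,5-trimethoxybenzaldehyde
Product: 11 (S)-4-benzyl-3-[(2S,3R)-2-(4-allyl-2,6-dimethoxyphenoxy)-3-hydroxy-3-(3,4,5-trimethoxyphenyl)propanoyl]oxazolidin-2-one, via Z-boron enolate 9 (not isolated), via boron aldolate 10 (not isolated)
Conditions: Bu2BOTf, iPr2NEt, CH2Cl2, −78 → 0 °C; 8, −78 → 0 °C; then pH 7 buffer, MeOH, 30% H2O2, 0 °C
Reagents that add atoms: dibutylboron triflate, CCCCB(CCCC)OS(=O)(=O)C(F)(F)F (its Bu2B group is carried only in 9 and 10 and is removed in the work-up)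
Why: Evans syn-aldol reaction in which soft enolisation gives the Z(O)-boron enolate 9, which adds to 8 through a closed Zimmerman–Traxler chair on the face away from the benzyl group of the dipole-opposed auxiliary, setting both stereocentres (2S,3R; the future 8R and 7R, threo) in one step.

Step 5
Reactants: 11 (S)-4-benzyl-3-[(2S,3R)-2-(4-allyl-2,6-dimethoxyphenoxy)-3-hydroxy-3-(3,4,5-trimethoxyphenyl)propanoyl]oxazolidin-2-one
Product: 12 (S)-4-benzyl-3-[(2S,3R)-2-(4-allyl-2,6-dimethoxyphenoxy)-3-(tert-butyldimethylsilyloxy)-3-(3,4,5-trimethoxyphenyl)propanoyl]oxazolidin-2-one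
Conditions: TBSOTf, 2,6-lutidine, CH2Cl2, −78 → 0 °C
Reagents that add atoms: tert-butyldimethylsilyl triflate, CC(C)(C)[Si](C)(C)OS(=O)(=O)C(F)(F)F
Why: O-silylation of the secondary benzylic alcohol with a silyl triflate and a hindered non-nucleophilic base proceeds without retro-aldol or epimerisation and masks O-7 for the hydride steps that follow.

Step 6
Reactants: 12 (S)-4-benzyl-3-[(2S,3R)-2-(4-allyl-2,6-dimethoxyphenoxy)-3-(tert-butyldimethylsilyloxy)-3-(3,4,5-trimethoxyphenyl)propanoyl]oxazolidin-2-one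
Product: 13 (2R,3R)-2-(4-allyl-2,6-dimethoxyphenoxy)-3-(tert-butyldimethylsilyloxy)-3-(3,4,5-trimethoxyphenyl)propan-1-ol
Conditions: LiBH4, H2O (1 equiv), Et2O, 0 °C → rt; aqueous work-up
Reagents that add atoms: none
Why: Reductive cleavage of the N-acyl oxazolidinone, in which lithium-chelated hydride attacks the exocyclic imide carbonyl, gives the primary alcohol and returns the auxiliary without epimerising C2 (the descriptor changes from S to R only through CIP priorities).

Step 7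
Reactants: 13 (2R,3R)-2-(4-allyl-2,6-dimethoxyphenoxy)-3-(tert-butyldimethylsilyloxy)-3-(3,4,5-trimethoxyphenyl)propan-1-ol
Product: 14 (2R,3R)-2-(4-allyl-2,6-dimethoxyphenoxy)-3-(tert-butyldimethylsilyloxy)-3-(3,4,5-trimethoxyphenyl)propyl 4-methylbenzenesulfonate
Conditions: TsCl, Et3N, DMAP (cat.), CH2Cl2, 0 °C → rt
Reagents that add atoms: 4-toluenesulfonyl chloride, Cc1ccc(cc1)S(Cl)(=O)=O
Why: DMAP-catalysed sulfonylation of the only free hydroxyl, a primary one, turns it into a leaving group without touching a stereocentre.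

Step 8
Reactants: 14 (2R,3R)-2-(4-allyl-2,6-dimethoxyphenoxy)-3-(tert-butyldimethylsilyloxy)-3-(3,4,5-trimethoxyphenyl)propyl 4-methylbenzenesulfonate
Product: 15 tert-butyl{[(1R,2R)-2-(4-allyl-2,6-dimethoxyphenoxy)-1-(3,4,5-trimethoxyphenyl)propyl]oxy}dimethylsilane
Conditions: LiEt3BH, THF, 0 °C → rt; then H2O
Reagents that add atoms: none
Why: SN2 hydride displacement of the primary tosylate by Super-Hydride, the most nucleophilic common hydride donor, replaces C–O by C–H at the non-stereogenic C9 while silyl ether, aryl ethers and the isolated alkene are inert.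

Step 9
Reactants: 15 tert-butyl{[(1R,2R)-2-(4-allyl-2,6-dimethoxyphenoxy)-1-(3,4,5-trimethoxyphenyl)propyl]oxy}dimethylsilane
Product: 16 (1R,2R)-2-(4-allyl-2,6-dimethoxyphenoxy)-1-(3,4,5-trimethoxyphenyl)propan-1-ol
Conditions: TBAF, THF, 0 °C → rt; aqueous work-up
Reagents that add atoms: none
Why: Fluoride-mediated desilylation, driven by the strong Si–F bond, frees the benzylic alcohol with retention because the C7–O bond is never broken.

Step 10
Reactants: 16 (1R,2R)-2-(4-allyl-2,6-dimethoxyphenoxy)-1-(3,4,5-trimethoxyphenyl)propan-1-ol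
Product: 17 (1R,2R)-2-(4-allyl-2,6-dimethoxyphenoxy)-1-(3,4,5-trimethoxyphenyl)propyl acetate
Conditions: Ac2O, pyridine, DMAP (cat.), CH2Cl2, rt
Reagents that add atoms: acetic anhydride, CC(=O)OC(C)=O
Why: DMAP-catalysed O-acylation (nucleophilic catalysis) of the secondary alcohol takes place at oxygen, so the (1R,2R) configuration is retained.

## Compound list

1 | 4-allyl-2,6-dimethoxyphenol (methoxyeugenol) | C=CCc1cc(OC)c(O)c(OC)c1 | starting material
2 | ethyl bromoacetate | CCOC(=O)CBr | starting material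
3 | ethyl 2-(4-allyl-2,6-dimethoxyphenoxy)acetate | C=CCc1cc(OC)c(OCC(=O)OCC)c(OC)c1 | intermediate
4 | 2-(4-allyl-2,6-dimethoxyphenoxy)acetic acid | C=CCc1cc(OC)c(OCC(=O)O)c(OC)c1 | intermediate
5 | (S)-4-benzyloxazolidin-2-one | O=C1OC[C@H](Cc2ccccc2)N1 | starting material
6 | 2-(4-allyl-2,6-dimethoxyphenoxy)acetic pivalic anhydride | C=CCc1cc(OC)c(OCC(=O)OC(=O)C(C)(C)C)c(OC)c1 | intermediate (not isolated)
7 | (S)-3-[2-(4-allyl-2,6-dimethoxyphenoxy)acetyl]-4-benzyloxazolidin-2-one | C=CCc1cc(OC)c(OCC(=O)N2[C@@H](Cc3ccccc3)COC2=O)c(OC)c1 | intermediate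
8 | 3,4,5-trimethoxybenzaldehyde | COc1cc(C=O)cc(OC)c1OC | starting material
9 | (Z)-dibutylboron enolate of 7 (enolate O cis to the aryloxy group) | C=CCc1cc(OC)c(O/C=C(\OB(CCCC)CCCC)N2[C@@H](Cc3ccccc3)COC2=O)c(OC)c1 | intermediate (not isolated)
10 | O-dibutylboryl derivative of aldol 11 (boron aldolate, 2S,3R) | C=CCc1cc(OC)c(O[C@H](C(=O)N2[C@@H](Cc3ccccc3)COC2=O)[C@H](OB(CCCC)CCCC)c4cc(OC)c(OC)c(OC)c4)c(OC)c1 | intermediate (not isolated)
11 | (S)-4-benzyl-3-[(2S,3R)-2-(4-allyl-2,6-dimethoxyphenoxy)-3-hydroxy-3-(3,4,5-trimethoxyphenyl)propanoyl]oxazolidin-2-one | C=CCc1cc(OC)c(O[C@H](C(=O)N2[C@@H](Cc3ccccc3)COC2=O)[C@H](O)c4cc(OC)c(OC)c(OC)c4)c(OC)c1 | intermediate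
12 | (S)-4-benzyl-3-[(2S,3R)-2-(4-allyl-2,6-dimethoxyphenoxy)-3-(tert-butyldimethylsilyloxy)-3-(3,4,5-trimethoxyphenyl)propanoyl]oxazolidin-2-one | C=CCc1cc(OC)c(O[C@H](C(=O)N2[C@@H](Cc3ccccc3)COC2=O)[C@H](O[Si](C)(C)C(C)(C)C)c4cc(OC)c(OC)c(OC)c4)c(OC)c1 | intermediate
13 | (2R,3R)-2-(4-allyl-2,6-dimethoxyphenoxy)-3-(tert-butyldimethylsilyloxy)-3-(3,4,5-trimethoxyphenyl)propan-1-ol | C=CCc1cc(OC)c(O[C@H](CO)[C@H](O[Si](C)(C)C(C)(C)C)c4cc(OC)c(OC)c(OC)c4)c(OC)c1 | intermediate
14 | (2R,3R)-2-(4-allyl-2,6-dimethoxyphenoxy)-3-(tert-butyldimethylsilyloxy)-3-(3,4,5-trimethoxyphenyl)propyl 4-methylbenzenesulfonate | C=CCc1cc(OC)c(O[C@H](COS(=O)(=O)c2ccc(C)cc2)[C@H](O[Si](C)(C)C(C)(C)C)c4cc(OC)c(OC)c(OC)c4)c(OC)c1 | intermediate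
15 | tert-butyl{[(1R,2R)-2-(4-allyl-2,6-dimethoxyphenoxy)-1-(3,4,5-trimethoxyphenyl)propyl]oxy}dimethylsilane | C=CCc1cc(OC)c(O[C@H](C)[C@H](O[Si](C)(C)C(C)(C)C)c4cc(OC)c(OC)c(OC)c4)c(OC)c1 | intermediate
16 | (1R,2R)-2-(4-allyl-2,6-dimethoxyphenoxy)-1-(3,4,5-trimethoxyphenyl)propan-1-ol (threo) | C=CCc1cc(OC)c(O[C@H](C)[C@H](O)c4cc(OC)c(OC)c(OC)c4)c(OC)c1 | intermediate
17 | (1R,2R)-2-(4-allyl-2,6-dimethoxyphenoxy)-1-(3,4,5-trimethoxyphenyl)propyl acetate (CNP0117299.1) | C=CCc1cc(OC)c(O[C@H](C)[C@H](OC(C)=O)c2cc(OC)c(OC)c(OC)c2)c(OC)c1 | target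

## Summary

Total step count: 10.
Longest linear sequence: 10 steps (1 → 17); 2, 5 and 8 are bought and enter directly.

Three steps most likely to fail, each with a fallback:

Step 4 (aldol). The bulky, Lewis-basic 2,6-dimethoxyaryloxy group may slow boron enolisation or erode syn selectivity, and the electron-rich aldehyde is a modest electrophile. The fallback sets out from acid 4 and changes both auxiliary and enolate metal. Acid 4 is coupled with (S)-4-benzylthiazolidine-2-thione (EDC·HCl, DMAP, CH2Cl2) to give (S)-2-(4-allyl-2,6-dimethoxyphenoxy)-1-(4-benzyl-2-thioxothiazolidin-3-yl)ethan-1-one F1. Its chlorotitanium enolate (TiCl4, iPr2NEt, NMP, CH2Cl2, −78 → 0 °C, Crimmins "Evans-syn" conditions) is more reactive and adds to 8 to give the (2S,3R)-syn aldol thiazolidinethione imide F2. Silylation (TBSOTf, 2,6-lutidine) gives the TBS-protected aldol thiazolidinethione imide F3. The very labile thioimide is then cleaved with NaBH4 in THF/EtOH at 0 °C, which comes back to the route at 13. The sense of induction would be confirmed by comparing this 13 with material from the main route.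

Step 6 (reductive removal of the auxiliary). The exocyclic carbonyl of 12 is flanked by the aryloxy and silyloxy-benzyl groups, so hydride may open the oxazolidinone ring instead. The fallback sets out from 11 and drops the protecting group. The unprotected aldol is reduced with NaBH4 in THF/H2O (free β-OH, much less hindered) to (1R,2R)-2-(4-allyl-2,6-dimethoxyphenoxy)-1-(3,4,5-trimethoxyphenyl)propane-1,3-diol F4. Selective sulfonylation of the primary hydroxyl (TsCl, Et3N, cat. Bu2SnO, CH2Cl2, 0 °C) gives (2R,3R)-2-(4-allyl-2,6-dimethoxyphenoxy)-3-hydroxy-3-(3,4,5-trimethoxyphenyl)propyl 4-methylbenzenesulfonate F5. LiAlH4 in THF at 0 °C then reduces the tosylate through the alkoxyaluminate and comes back to the route at 16, bypassing steps 5–9.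

Step 8 (C9 deoxygenation). On the β-branched, β-oxygenated tosylate 14, hydride may attack sulfur (returning 13) or react sluggishly. The fallback sets out from 13 and replaces the sulfonate by a leaving group that can only be attacked at carbon. Appel iodination (I2, PPh3, imidazole, CH2Cl2, 0 °C → rt) gives tert-butyl{[(1R,2S)-2-(4-allyl-2,6-dimethoxyphenoxy)-3-iodo-1-(3,4,5-trimethoxyphenyl)propyl]oxy}dimethylsilane F6. Polar reduction with NaBH4 in DMSO (25 → 60 °C) then comes back to the route at 15. Radical (Bu3SnH) and zinc reductions are avoided because a C9 radical or organozinc β to the aryloxy group would eliminate the phenol.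

Further compounds
F1 | step 4 | (S)-2-(4-allyl-2,6-dimethoxyphenoxy)-1-(4-benzyl-2-thioxothiazolidin-3-yl)ethan-1-one | C=CCc1cc(OC)c(OCC(=O)N2[C@@H](Cc3ccccc3)CSC2=S)c(OC)c1
F2 | step 4 | (2S,3R)-2-(4-allyl-2,6-dimethoxyphenoxy)-1-[(S)-4-benzyl-2-thioxothiazolidin-3-yl]-3-hydroxy-3-(3,4,5-trimethoxyphenyl)propan-1-one | C=CCc1cc(OC)c(O[C@H](C(=O)N2[C@@H](Cc3ccccc3)CSC2=S)[C@H](O)c4cc(OC)c(OC)c(OC)c4)c(OC)c1
F3 | step 4 | (2S,3R)-2-(4-allyl-2,6-dimethoxyphenoxy)-1-[(S)-4-benzyl-2-thioxothiazolidin-3-yl]-3-(tert-butyldimethylsilyloxy)-3-(3,4,5-trimethoxyphenyl)propan-1-one | C=CCc1cc(OC)c(O[C@H](C(=O)N2[C@@H](Cc3ccccc3)CSC2=S)[C@H](O[Si](C)(C)C(C)(C)C)c4cc(OC)c(OC)c(OC)c4)c(OC)c1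
F4 | step 6 | (1R,2R)-2-(4-allyl-2,6-dimethoxyphenoxy)-1-(3,4,5-trimethoxyphenyl)propane-1,3-diol | C=CCc1cc(OC)c(O[C@H](CO)[C@H](O)c4cc(OC)c(OC)c(OC)c4)c(OC)c1
F5 | step 6 | (2R,3R)-2-(4-allyl-2,6-dimethoxyphenoxy)-3-hydroxy-3-(3,4,5-trimethoxyphenyl)propyl 4-methylbenzenesulfonate | C=CCc1cc(OC)c(O[C@H](COS(=O)(=O)c2ccc(C)cc2)[C@H](O)c4cc(OC)c(OC)c(OC)c4)c(OC)c1
F6 | step 8 | tert-butyl{[(1R,2S)-2-(4-allyl-2,6-dimethoxyphenoxy)-3-iodo-1-(3,4,5-trimethoxyphenyl)propyl]oxy}dimethylsilane | C=CCc1cc(OC)c(O[C@H](CI)[C@H](O[Si](C)(C)C(C)(C)C)c4cc(OC)c(OC)c(OC)c4)c(OC)c1
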